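**Retrosynthetic overview**
- Z-enol ester ⇐ terminal alkyne + 3-methylbut-2-enoic acid (Ru-catalysed anti-Markovnikov addition, last step).
- Key step: the side-chain C–C bond of the 1,4-diketone ⇐ acetyl radical (from pyruvic acid) + α′-methylene dienone; reduction and protonation of the adduct radical set C7 cis to C6.
- C6 ethynyl ⇐ ligand-controlled Rh conjugate alkynylation of a cross-conjugated cycloheptadienone; CH2OH ⇐ Morita–Baylis–Hillman reaction on the other enone arm.
- Seven-membered ring ⇐ radical one-carbon ring expansion (cyclopropyloxy radical β-scission) of a siloxybicyclo[4.1.0]heptane.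
- Quaternary C5 ⇐ Cu-catalysed asymmetric conjugate addition to 3-methylcyclohex-2-enone. Ring order: the six-membered ring is bought and enlarged in step 2 to the only ring of the target.

Assumption: ring locants in the text are those of the ring ketone (C1 = ring C=O, C2 = CH2OH carbon, C5 = quaternary carbon, C6 = carbon bearing the two-carbon unit, C7 = carbon bearing 2-oxopropyl; target = 5R,6S,7R), and each chiral ligand is used as the enantiomer that gives the descriptor written.

**Step 1**
Reactants: 1 3-methylcyclohex-2-en-1-one; 2 5-bromo-2-methylpent-2-ene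
Product: 6 (5S)-5-methyl-5-(4-methylpent-3-en-1-yl)-1-[(trimethylsilyl)oxy]bicyclo[4.1.0]heptane, via homoprenylmagnesium bromide 3 (not isolated), via bromomagnesium enolate 4 (not isolated), via silyl enol ether 5 (not isolated)
Conditions: 2, Mg, Et2O, 35 °C; then 1, Cu(OTf)2 (3 mol%), chiral C2-symmetric imidazolinium salt (carbene precursor, 4 mol%), Et2O, 0 °C; TMSCl, Et3N, 0 → 25 °C; solvent switch to CH2Cl2, Et2Zn (1.1 equiv), CH2I2 (1.1 equiv), 0 °C
Reagents that add atoms: chlorotrimethylsilane C[Si](C)(C)Cl; diiodomethane ICI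
Why: Copper-catalysed asymmetric conjugate addition of the Grignard reagent (the chiral carbene ligand chooses the enone face and sets the quaternary carbon, 5S in 6) gives the regiodefined enolate, which is silylated and cyclopropanated (Furukawa-type Simmons–Smith reaction) at the electron-rich enol ether in preference to the isolated trisubstituted alkene; the two cyclopropane centres are lost in step 2.

**Step 2**
Reactants: 6 (5S)-5-methyl-5-(4-methylpent-3-en-1-yl)-1-[(trimethylsilyl)oxy]bicyclo[4.1.0]heptane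
Product: 8 (4S)-4-methyl-4-(4-methylpent-3-en-1-yl)cyclohept-2-en-1-one, via chloro ketone 7 (not isolated)
Conditions: FeCl3 (1.2 equiv), CuCl2 (3 equiv), DMF, −10 → 25 °C; then NaOAc, MeOH, 65 °C
Reagents that add atoms: none
Why: Saegusa-type radical ring expansion: FeCl3 oxidises the siloxycyclopropane to a cyclopropyloxy radical, β-scission of the ring-fusion bond gives the seven-membered β-keto radical at C6, CuCl2 chlorinates it by ligand transfer (about 10^9 M−1 s−1, faster than cyclisation onto the side-chain alkene), and acetate then eliminates HCl (E1cB) to the enone.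

**Step 3**
Reactants: 8 (4S)-4-methyl-4-(4-methylpent-3-en-1-yl)cyclohept-2-en-1-one
Product: 9 (4R)-4-methyl-4-(4-methylpent-3-en-1-yl)cyclohepta-2,6-dien-1-one
Conditions: IBX (2.5 equiv), 4-methoxypyridine N-oxide (2.5 equiv), DMSO, 25 → 45 °C
Reagents that add atoms: none
Why: IBX dehydrogenation through the only available enol (toward C2, since C5 is quaternary) gives the cross-conjugated dienone and cannot run on to a tropone.

**Step 4**
Reactants: 9 (4R)-4-methyl-4-(4-methylpent-3-en-1-yl)cyclohepta-2,6-dien-1-one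
Product: 10 (5R)-2-(hydroxymethyl)-5-methyl-5-(4-methylpent-3-en-1-yl)cyclohepta-2,6-dien-1-one
Conditions: 37% aq. HCHO (3 equiv), DMAP (0.3 equiv), THF–H2O, 25 °C
Reagents that add atoms: formaldehyde C=O
Why: Morita–Baylis–Hillman reaction: DMAP adds only to the unhindered β-carbon C3 (C6 is neopentyl-like), so formaldehyde is taken up at C2 alone.

**Step 5**
Reactants: 10 (5R)-2-(hydroxymethyl)-5-methyl-5-(4-methylpent-3-en-1-yl)cyclohepta-2,6-dien-1-one; 11 ethynyltri(propan-2-yl)silane
Product: 13 (5R,6S)-6-ethynyl-2-(hydroxymethyl)-5-methyl-5-(4-methylpent-3-en-1-yl)cyclohept-2-en-1-one, via silylalkynyl ketone 12 (not isolated)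
Conditions: [Rh(OAc)(C2H4)2]2 (2.5 mol%), (R)-DTBM-SEGPHOS (5.5 mol%), 1,4-dioxane, 80 °C; then TBAF, THF, 25 °C
Reagents that add atoms: none
Why: Rhodium-catalysed asymmetric conjugate alkynylation followed by fluoride protodesilylation: the α-substituted C2=C3 arm resists carbometallation so the alkynylrhodium adds at C6, and because the methyl group and the side-chain CH2 on C5 are sterically alike the chiral bisphosphine alone fixes C6 as 6S, alkynyl cis to the side chain.

**Step 6**
Reactants: 13 (5R,6S)-6-ethynyl-2-(hydroxymethyl)-5-methyl-5-(4-methylpent-3-en-1-yl)cyclohept-2-en-1-one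
Product: 14 (5R,6S)-6-ethynyl-2-(hydroxymethyl)-5-methyl-7-methylidene-5-(4-methylpent-3-en-1-yl)cyclohept-2-en-1-one
Conditions: (CH2O)n, i-Pr2NH·CF3CO2H (1 equiv), THF, 65 °C
Reagents that add atoms: formaldehyde (as paraformaldehyde) C=O
Why: Amine-salt-promoted α-methylenation (Mannich condensation then β-elimination) at C7, the only enolisable saturated α-carbon, gives the cross-conjugated α′-methylene ketone; C6 is not enolisable and keeps its configuration.

**Step 7 (key step)**
Reactants: 14 (5R,6S)-6-ethynyl-2-(hydroxymethyl)-5-methyl-7-methylidene-5-(4-methylpent-3-en-1-yl)cyclohept-2-en-1-one; 15 2-oxopropanoic acid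
Product: 16 (5R,6S,7R)-6-ethynyl-2-(hydroxymethyl)-5-methyl-5-(4-methylpent-3-en-1-yl)-7-(2-oxopropyl)cyclohept-2-en-1-one
Conditions: [Ir{dF(CF3)ppy}2(dtbbpy)]PF6 (1 mol%), K2HPO4 (20 mol%), DME–H2O (10:1), blue LEDs, 25 °C
Reagents that add atoms: none
Why: Radical acyl Giese addition: photoredox decarboxylation of pyruvic acid by the excited trivalent iridium complex gives the nucleophilic acetyl radical, which adds to the unhindered exocyclic CH2 (not to the α-substituted C3) to forge the 1,4-diketone C–C bond, and the C7 radical is reduced to the enolate and protonated anti to the pseudoaxial C6 ethynyl group (A(1,2) strain), giving the kinetic 6,7-cis isomer (7R).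

**Step 8**
Reactants: 16 (5R,6S,7R)-6-ethynyl-2-(hydroxymethyl)-5-methyl-5-(4-methylpent-3-en-1-yl)-7-(2-oxopropyl)cyclohept-2-en-1-one; 17 3-methylbut-2-enoic acid
Product: 18 (Z)-2-[(1S,2R,7R)-4-(hydroxymethyl)-7-methyl-7-(4-methylpent-3-en-1-yl)-3-oxo-2-(2-oxopropyl)cyclohept-4-en-1-yl]ethenyl 3-methylbut-2-enoate
Conditions: Ru(2-methylallyl)2(dppb) (3 mol%), toluene, 45 °C
Reagents that add atoms: none
Why: Anti-Markovnikov addition of the carboxylic acid to the terminal alkyne through a vinylidene of divalent ruthenium gives the Z-enol ester under neutral conditions that do not epimerise C7 or touch the alcohol, ketones and alkenes.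

**Compound list**
1 | 3-methylcyclohex-2-en-1-one | CC1=CC(=O)CCC1 | starting material
2 | 5-bromo-2-methylpent-2-ene | CC(C)=CCCBr | starting material
3 | (4-methylpent-3-en-1-yl)magnesium bromide | CC(C)=CCC[Mg]Br | intermediate
4 | bromomagnesium (3S)-3-methyl-3-(4-methylpent-3-en-1-yl)cyclohex-1-en-1-olate | Br[Mg]OC1=C[C@](C)(CCC=C(C)C)CCC1 | intermediate
5 | trimethyl{[(3S)-3-methyl-3-(4-methylpent-3-en-1-yl)cyclohex-1-en-1-yl]oxy}silane | C[Si](C)(C)OC1=C[C@](C)(CCC=C(C)C)CCC1 | intermediate
6 | (5S)-5-methyl-5-(4-methylpent-3-en-1-yl)-1-[(trimethylsilyl)oxy]bicyclo[4.1.0]heptane (both cis-fused cyclopropane diastereomers) | C[Si](C)(C)OC12CC1[C@](C)(CCC=C(C)C)CCC2 | intermediate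
7 | (4S)-3-chloro-4-methyl-4-(4-methylpent-3-en-1-yl)cycloheptan-1-one (both C3 epimers) | O=C1CCC[C@@](C)(CCC=C(C)C)C(Cl)C1 | intermediate
8 | (4S)-4-methyl-4-(4-methylpent-3-en-1-yl)cyclohept-2-en-1-one | O=C1CCC[C@@](C)(CCC=C(C)C)C=C1 | intermediate
9 | (4R)-4-methyl-4-(4-methylpent-3-en-1-yl)cyclohepta-2,6-dien-1-one | O=C1C=CC[C@@](C)(CCC=C(C)C)C=C1 | intermediate
10 | (5R)-2-(hydroxymethyl)-5-methyl-5-(4-methylpent-3-en-1-yl)cyclohepta-2,6-dien-1-one | O=C1C(CO)=CC[C@@](C)(CCC=C(C)C)C=C1 | intermediate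
11 | ethynyltri(propan-2-yl)silane | C#C[Si](C(C)C)(C(C)C)C(C)C | starting material
12 | (5R,6S)-2-(hydroxymethyl)-5-methyl-5-(4-methylpent-3-en-1-yl)-6-{[tri(propan-2-yl)silyl]ethynyl}cyclohept-2-en-1-one | O=C1C(CO)=CC[C@@](C)(CCC=C(C)C)[C@@H](C#C[Si](C(C)C)(C(C)C)C(C)C)C1 | intermediate
13 | (5R,6S)-6-ethynyl-2-(hydroxymethyl)-5-methyl-5-(4-methylpent-3-en-1-yl)cyclohept-2-en-1-one | O=C1C(CO)=CC[C@@](C)(CCC=C(C)C)[C@@H](C#C)C1 | intermediate
14 | (5R,6S)-6-ethynyl-2-(hydroxymethyl)-5-methyl-7-methylidene-5-(4-methylpent-3-en-1-yl)cyclohept-2-en-1-one | C=C1C(=O)C(CO)=CC[C@@](C)(CCC=C(C)C)[C@H]1C#C | intermediate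
15 | 2-oxopropanoic acid (pyruvic acid) | CC(=O)C(=O)O | starting material
16 | (5R,6S,7R)-6-ethynyl-2-(hydroxymethyl)-5-methyl-5-(4-methylpent-3-en-1-yl)-7-(2-oxopropyl)cyclohept-2-en-1-one | CC(=O)C[C@H]1C(=O)C(CO)=CC[C@@](C)(CCC=C(C)C)[C@H]1C#C | intermediate
17 | 3-methylbut-2-enoic acid | CC(C)=CC(=O)O | starting material
18 | (Z)-2-[(1S,2R,7R)-4-(hydroxymethyl)-7-methyl-7-(4-methylpent-3-en-1-yl)-3-oxo-2-(2-oxopropyl)cyclohept-4-en-1-yl]ethenyl 3-methylbut-2-enoate | CC(=O)C[C@H]1C(=O)C(CO)=CC[C@@](C)(CCC=C(C)C)[C@H]1/C=C\OC(=O)C=C(C)C | target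

**Step count**
Total steps: 8. Longest linear sequence: 8 (1 → 18).

**Three steps most likely to fail**

Step 2 (radical ring expansion). The C6 radical can close onto the side-chain alkene (5-exo) before it is chlorinated, and the zinc carbenoid of step 1 may also attack that alkene. The fallback sets out from 1 and comes back at 8, carrying the alkene in masked form. Compound 1 is taken through the step 1 protocol with [2-(1,3-dioxolan-2-yl)ethyl]magnesium bromide F1 (from 2-(2-bromoethyl)-1,3-dioxolane and Mg). This gives, through the bromomagnesium enolate F2 and the silyl enol ether F3, the siloxycyclopropane F4. FeCl3 in DMF and then NaOAc in MeOH give, through the chloro ketone F5, the enone acetal F6. 1 M HCl in THF frees the aldehyde F7. Wittig reaction with propan-2-ylidenetriphenyl-λ5-phosphane F8 (from isopropyltriphenylphosphonium iodide and n-BuLi) at −78 °C, where the aldehyde reacts before the enone, gives 8.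

Step 5 (conjugate alkynylation). Addition at the neopentyl-like C6 may be slow, the alkyne may dimerise, the other enone arm may react, or ligand control may be weak. The fallback sets out from 10 and comes back at 12, delivering the alkynyl group by rearrangement instead of intermolecular addition. Lithium [tri(propan-2-yl)silyl]acetylide F9 (from 11 and n-BuLi, 2.2 equiv) adds 1,2 to the ketone of 10 to give the tertiary alcohol F10. [Rh(OH)(cod)]2 with the same chiral bisphosphine in toluene at 60 °C forms the rhodium alkoxide, which undergoes β-alkynyl elimination and conjugate re-addition (formal 1,3-alkynyl shift) to give 12. Compound 12 is then desilylated as in step 5.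

Step 7 (key radical acylation). The enolate may be protonated on the wrong face (the axial methyl on C5 hinders the face opposite the ethynyl group), the acetyl radical may add elsewhere, or the 1,4-diketone may undergo aldol closure.

**Further compounds**
F1 | step 2 | [2-(1,3-dioxolan-2-yl)ethyl]magnesium bromide | Br[Mg]CCC1OCCO1
F2 | step 2 | bromomagnesium (3S)-3-[2-(1,3-dioxolan-2-yl)ethyl]-3-methylcyclohex-1-en-1-olate | Br[Mg]OC1=C[C@](C)(CCC2OCCO2)CCC1
F3 | step 2 | {[(3S)-3-[2-(1,3-dioxolan-2-yl)ethyl]-3-methylcyclohex-1-en-1-yl]oxy}trimethylsilane | C[Si](C)(C)OC1=C[C@](C)(CCC2OCCO2)CCC1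
F4 | step 2 | (5S)-5-[2-(1,3-dioxolan-2-yl)ethyl]-5-methyl-1-[(trimethylsilyl)oxy]bicyclo[4.1.0]heptane | C[Si](C)(C)OC12CC1[C@](C)(CCC3OCCO3)CCC2
F5 | step 2 | (4S)-3-chloro-4-[2-(1,3-dioxolan-2-yl)ethyl]-4-methylcycloheptan-1-one | O=C1CCC[C@@](C)(CCC2OCCO2)C(Cl)C1
F6 | step 2 | (4S)-4-[2-(1,3-dioxolan-2-yl)ethyl]-4-methylcyclohept-2-en-1-one | O=C1CCC[C@@](C)(CCC2OCCO2)C=C1
F7 | step 2 | 3-[(1S)-1-methyl-4-oxocyclohept-2-en-1-yl]propanal | O=C1CCC[C@@](C)(CCC=O)C=C1
F8 | step 2 | propan-2-ylidenetriphenyl-λ5-phosphane | CC(C)=P(c1ccccc1)(c1ccccc1)c1ccccc1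
F9 | step 5 | lithium [tri(propan-2-yl)silyl]acetylide | [Li]C#C[Si](C(C)C)(C(C)C)C(C)C
F10 | step 5 | (5R)-2-(hydroxymethyl)-5-methyl-5-(4-methylpent-3-en-1-yl)-1-{[tri(propan-2-yl)silyl]ethynyl}cyclohepta-2,6-dien-1-ol (both C1 epimers) | OCC1=CC[C@@](C)(CCC=C(C)C)C=CC1(O)C#C[Si](C(C)C)(C(C)C)C(C)C
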